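**Retrosynthetic overview** (azulene numbering: five-membered ring C1–C3, C3a, C8a; seven-membered ring C3a, C4–C8, C8a)
1. Ester C–O → 4-acetoxybenzoic acid + 3β,4α-diol; C4 carbinol ← conjugated enone by hydroxyl-directed reduction; enone ← C4 ketone with the alkene one position further round the ring (C6=C7).
2. Key disconnection: C4–C5 and C3a–C8a in one operation, by intramolecular rhodium-catalysed (5+2) cycloaddition of a vinylcyclopropane with a tethered alkynylsilane; the five- and seven-membered rings close together.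
3. Enabling feature: ring atoms C5–C6(Me)–C7–C8–C8a are an isoprene unit (isopropenyl C5=C6 on cyclopropane C7–C8–C8a) and C4–C3a is a two-carbon alkyne; C8a carries the C1–C2–C3 tether, and silicon on C4 is a masked ketone that later pulls the alkene to C5=C6.
4. Ring order: cyclopropane first (Charette cyclopropanation of nerol fixes C8a), then both carbocycles in the key step; C3 is set before it by ketone alkynylation, C3a and C4 after it by equilibration and directed reduction.

Key step: step 9

Remark: benzyl(ethynyl)dimethylsilane is assumed not to be stocked and is made in step 5; β is the face of the C8a methyl group, α the opposite face.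

Step 1
Reactants: 1 nerol [(2Z)-3,7-dimethylocta-2,6-dien-1-ol]; 2 diiodomethane
Product: 3 [(1S,2R)-2-methyl-2-(4-methylpent-3-en-1-yl)cyclopropyl]methanol
Conditions: Et2Zn, CH2I2, DME, (4R,5R)-2-butyl-N,N,N',N'-tetramethyl-1,3,2-dioxaborolane-4,5-dicarboxamide (1.2 equiv), CH2Cl2, −10 °C → rt
Reagents that add atoms: diiodomethane, ICI
Why: Charette asymmetric Simmons–Smith cyclopropanation: the zinc alkoxide of 1, bound to the chiral dioxaborolane, directs methylene transfer to the allylic alkene only, syn-stereospecific addition to the Z-alkene puts CH2OH and the homoprenyl chain cis, and the (4R,5R) ligand should select the face that makes the carbinol-bearing ring carbon S and the methyl-bearing ring carbon R.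

Step 2
Reactants: 3 [(1S,2R)-2-methyl-2-(4-methylpent-3-en-1-yl)cyclopropyl]methanol
Product: 5 1-[(1R,2S)-2-(hydroxymethyl)-1-methylcyclopropyl]-4-methylpentan-3-ol (both C3 epimers), via alkylborane 4 (not isolated)
Conditions: BH3·THF (2.5 equiv), THF, 0 °C → rt; then NaOH, H2O2, 0 °C
Reagents that add atoms: hydrogen peroxide, OO
Why: Hydroboration–oxidation: boron adds to the less substituted carbon of the remaining trisubstituted alkene (the O–H only consumes one hydride and the cyclopropane is inert to borane), and C–B oxidation with retention gives the secondary alcohol, whose uncontrolled stereocentre is erased in step 3.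

Step 3
Reactants: 5 1-[(1R,2S)-2-(hydroxymethyl)-1-methylcyclopropyl]-4-methylpentan-3-ol
Product: 6 (1S,2R)-2-methyl-2-(4-methyl-3-oxopentyl)cyclopropane-1-carbaldehyde
Conditions: (n-Pr)4N[RuO4] (5 mol %), N-methylmorpholine N-oxide (3 equiv), 4 Å MS, CH2Cl2, rt
Reagents that add atoms: none
Why: Ley–Griffith oxidation: the perruthenate/N-oxide couple takes the primary alcohol to the aldehyde and the secondary alcohol to the ketone under neutral conditions that should neither epimerise nor over-oxidise the cis-cyclopropanecarbaldehyde.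

Step 4
Reactants: 6 (1S,2R)-2-methyl-2-(4-methyl-3-oxopentyl)cyclopropane-1-carbaldehyde; 7 methylmagnesium bromide
Product: 8 1-[(1R,2S)-2-(1-hydroxyethyl)-1-methylcyclopropyl]-4-methylpentan-3-one (both carbinol epimers)
Conditions: MeMgBr (1.1 equiv), THF, −78 °C; then H2O
Reagents that add atoms: methylmagnesium bromide, C[Mg]Br
Why: Chemoselective Grignard addition: at −78 °C one equivalent of MeMgBr should add to the aldehyde and leave the α-branched isopropyl ketone alone; the unselective new carbinol centre is erased in step 7.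

Step 5
Reactants: 9 ethynylmagnesium bromide; 10 benzyl(chloro)dimethylsilane
Product: 11 benzyl(ethynyl)dimethylsilane
Conditions: THF, 0 °C → rt
Reagents that add atoms: benzyl(chloro)dimethylsilane, C[Si](C)(Cl)Cc1ccccc1
Why: Nucleophilic substitution at silicon by an alkynyl Grignard reagent, the standard preparation of alkynylsilanes.

Step 6
Reactants: 8 1-[(1R,2S)-2-(1-hydroxyethyl)-1-methylcyclopropyl]-4-methylpentan-3-one; 11 benzyl(ethynyl)dimethylsilane
Product: 12 (3R)-1-[benzyl(dimethyl)silyl]-5-[(1R,2S)-2-(1-hydroxyethyl)-1-methylcyclopropyl]-3-(propan-2-yl)pent-1-yn-3-ol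
Conditions: 11 (3 equiv), Me2Zn (4 equiv), N,N'-bis(3,5-di-tert-butylsalicylidene)-trans-1,2-cyclohexanediamine (20 mol %, the enantiomer that gives Si-face addition), toluene, rt; then H2O
Reagents that add atoms: benzyl(ethynyl)dimethylsilane, C#C[Si](C)(C)Cc1ccccc1
Why: Catalytic enantioselective addition of an alkynylzinc (formed in the flask from 11 and Me2Zn) to a ketone under zinc–salen Lewis acid/Lewis base activation: reagent control should deliver the alkynyl group to the Si face (O > i-Pr > CH2) and set the 3R carbinol, while the remote secondary alcohol rides along as its zinc alkoxide.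

Step 7
Reactants: 12 (3R)-1-[benzyl(dimethyl)silyl]-5-[(1R,2S)-2-(1-hydroxyethyl)-1-methylcyclopropyl]-3-(propan-2-yl)pent-1-yn-3-ol
Product: 13 1-[(1S,2R)-2-{(3R)-5-[benzyl(dimethyl)silyl]-3-hydroxy-3-(propan-2-yl)pent-4-yn-1-yl}-2-methylcyclopropyl]ethan-1-one
Conditions: (n-Pr)4N[RuO4] (5 mol %), N-methylmorpholine N-oxide (1.5 equiv), 4 Å MS, CH2Cl2, rt
Reagents that add atoms: none
Why: Ley–Griffith oxidation of the secondary cyclopropyl carbinol to the methyl ketone; the tertiary propargylic alcohol cannot be oxidised and the alkynylsilane is inert.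

Step 8
Reactants: 13 1-[(1S,2R)-2-{(3R)-5-[benzyl(dimethyl)silyl]-3-hydroxy-3-(propan-2-yl)pent-4-yn-1-yl}-2-methylcyclopropyl]ethan-1-one; 14 methyltriphenylphosphonium bromide
Product: 15 (3R)-1-[benzyl(dimethyl)silyl]-5-[(1R,2R)-1-methyl-2-(prop-1-en-2-yl)cyclopropyl]-3-(propan-2-yl)pent-1-yn-3-ol
Conditions: Ph3PCH3Br (3 equiv), n-BuLi (2.9 equiv), THF, 0 °C; then 13, −20 °C → rt
Reagents that add atoms: methyltriphenylphosphonium bromide, C[P+](c1ccccc1)(c1ccccc1)c1ccccc1.[Br-]
Why: Wittig methylenation with a non-stabilised ylide (one extra equivalent is spent on the tertiary O–H), run cold to avoid epimerisation at the ring carbon α to the ketone, turns the acetyl group into the isopropenyl group and completes the cis-vinylcyclopropane.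

Step 9
Reactants: 15 (3R)-1-[benzyl(dimethyl)silyl]-5-[(1R,2R)-1-methyl-2-(prop-1-en-2-yl)cyclopropyl]-3-(propan-2-yl)pent-1-yn-3-ol
Product: 16 (3R,8aR)-4-[benzyl(dimethyl)silyl]-6,8a-dimethyl-3-(propan-2-yl)-1,2,3,5,8,8a-hexahydroazulen-3-ol
Conditions: [Rh(CO)2Cl]2 (5 mol %), toluene (0.02 M), 70 °C, Ar
Reagents that add atoms: none
Why: Proposed new method: monovalent rhodium, held by the isopropenyl group, should insert with retention into the adjacent cyclopropane bond that leads to the fully substituted ring carbon (the future C7···C8a), giving a σ-alkyl/π-allyl rhodacycle, after which the tethered alkyne inserts into the Rh–C8a bond and C4–C5 reductive elimination at the outer allyl carbon releases the cyclohepta-1,4-diene. The closest known reaction type is the rhodium-catalysed intramolecular (5+2) cycloaddition of yne-vinylcyclopropanes and its variant with an alkene tethered to the ring carbon cis to the vinyl group; new here are the alkyne partner on that ring carbon and metalation of a fully substituted carbon. The five-membered ring closes by 5-exo-dig migratory insertion (C3a–C8a, creating the quaternary centre) and the seven-membered ring by reductive elimination from an eight-membered rhodacycle (C4–C5). No stereocentre is created: C8a keeps the configuration set in step 1 because C–C oxidative addition and migratory insertion both go with retention, and C3 is a spectator. The step needs cleavage of the C7–C8a bond instead of C7–C8 (only rhodium on C8a can reach the alkyne through the three-atom tether, helped by the Thorpe–Ingold effect of quaternary C3), (5+2) instead of (3+2) closure (favoured by the cis relation of isopropenyl group and tether inherited from the Z-alkene of nerol), and a temperature below the onset of the homodienyl 1,5-hydrogen shift of cis-alkyl vinylcyclopropanes; the silyl group blocks alkyne oligomerisation and places a masked carbonyl on C4.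

Step 10
Reactants: 16 (3R,8aR)-4-[benzyl(dimethyl)silyl]-6,8a-dimethyl-3-(propan-2-yl)-1,2,3,5,8,8a-hexahydroazulen-3-ol
Product: 18 (3R,3aR,8aR)-3-hydroxy-6,8a-dimethyl-3-(propan-2-yl)-2,3,3a,5,8,8a-hexahydroazulen-4(1H)-one, via cyclic siloxane 17 (not isolated)
Conditions: TBAF (3 equiv), THF, 0 °C; then KHCO3, 30% H2O2, MeOH, 0 °C → rt; Na2S2O3 work-up
Reagents that add atoms: hydrogen peroxide, OO
Why: Tamao–Fleming oxidation of an alkenyl(benzyl)dimethylsilane: fluoride removes the benzyl group with help from the cis-disposed 3-alkoxide to give cyclic siloxane 17, peroxide then shifts C4 from silicon to oxygen with retention, and the liberated enol ketonises (any C3a epimer formed on protonation is converged in step 11).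

Step 11
Reactants: 18 (3R,3aR,8aR)-3-hydroxy-6,8a-dimethyl-3-(propan-2-yl)-2,3,3a,5,8,8a-hexahydroazulen-4(1H)-one
Product: 19 (3R,3aR,8aS)-3-hydroxy-6,8a-dimethyl-3-(propan-2-yl)-2,3,3a,7,8,8a-hexahydroazulen-4(1H)-one
Conditions: DBU (0.5 equiv), CH2Cl2, rt (40 °C if needed)
Reagents that add atoms: none
Why: Base-mediated isomerisation through the dienolate moves the alkene into conjugation (β,γ- to α,β-unsaturated ketone), and enolisation towards C3a should settle the ring fusion in the trans form, expected to be favoured thermodynamically because C4 then lies cis to the 3-hydroxyl (O–H···O=C hydrogen bond) and trans to the isopropyl group.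

Step 12
Reactants: 19 (3R,3aR,8aS)-3-hydroxy-6,8a-dimethyl-3-(propan-2-yl)-2,3,3a,7,8,8a-hexahydroazulen-4(1H)-one
Product: 20 (3R,3aS,4S,8aS)-6,8a-dimethyl-3-(propan-2-yl)-1,2,3,3a,4,7,8,8a-octahydroazulene-3,4-diol
Conditions: Me4NBH(OAc)3 (5 equiv), MeCN/AcOH (1:1), −30 → −10 °C
Reagents that add atoms: none
Why: Evans–Saksena reduction: the tertiary 3β-hydroxyl exchanges onto boron and delivers hydride intramolecularly to the β face of the C4 carbonyl (1,2-reduction of the enone), which should give the 1,3-anti diol with the new hydroxyl α (4S).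

Step 13
Reactants: 20 (3R,3aS,4S,8aS)-6,8a-dimethyl-3-(propan-2-yl)-1,2,3,3a,4,7,8,8a-octahydroazulene-3,4-diol; 21 4-(acetyloxy)benzoic acid
Product: 22 (3R,3aS,4S,8aS)-3-hydroxy-6,8a-dimethyl-3-(propan-2-yl)-1,2,3,3a,4,7,8,8a-octahydroazulen-4-yl 4-(acetyloxy)benzoate
Conditions: 21 (1.5 equiv), DCC (1.6 equiv), DMAP (0.3 equiv), CH2Cl2, rt
Reagents that add atoms: 4-(acetyloxy)benzoic acid, CC(=O)Oc1ccc(cc1)C(=O)O
Why: Steglich esterification: the DMAP-activated acyl group is taken up by the secondary allylic alcohol only, the hindered tertiary alcohol being inert, and the phenol is carried as its acetate so that the acid cannot acylate itself.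

Step 14
Reactants: 22 (3R,3aS,4S,8aS)-3-hydroxy-6,8a-dimethyl-3-(propan-2-yl)-1,2,3,3a,4,7,8,8a-octahydroazulen-4-yl 4-(acetyloxy)benzoate
Product: 23 (3R,3aS,4S,8aS)-3-hydroxy-6,8a-dimethyl-3-(propan-2-yl)-1,2,3,3a,4,7,8,8a-octahydroazulen-4-yl 4-hydroxybenzoate
Conditions: pyrrolidine (3 equiv), CH2Cl2, 0 °C → rt
Reagents that add atoms: none
Why: Chemoselective aminolysis: pyrrolidine cleaves the activated aryl acetate far faster than the hindered secondary alkyl benzoate (which becomes still less electrophilic once the phenol is free), and no stereocentre is touched.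

**Compound list**
1 | nerol, (2Z)-3,7-dimethylocta-2,6-dien-1-ol | CC(C)=CCC/C(C)=C\CO | starting material
2 | diiodomethane | ICI | starting material
3 | [(1S,2R)-2-methyl-2-(4-methylpent-3-en-1-yl)cyclopropyl]methanol | OC[C@H]1C[C@@]1(C)CCC=C(C)C | intermediate
4 | alkylborane: {[(1S,2R)-2-(3-boranyl-4-methylpentyl)-2-methylcyclopropyl]methoxy}borane (C3 epimers) | BOC[C@H]1C[C@@]1(C)CCC(B)C(C)C | intermediate
5 | 1-[(1R,2S)-2-(hydroxymethyl)-1-methylcyclopropyl]-4-methylpentan-3-ol (C3 epimers) | OC[C@H]1C[C@@]1(C)CCC(O)C(C)C | intermediate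
6 | (1S,2R)-2-methyl-2-(4-methyl-3-oxopentyl)cyclopropane-1-carbaldehyde | O=C[C@H]1C[C@@]1(C)CCC(=O)C(C)C | intermediate
7 | methylmagnesium bromide | C[Mg]Br | starting material
8 | 1-[(1R,2S)-2-(1-hydroxyethyl)-1-methylcyclopropyl]-4-methylpentan-3-one (carbinol epimers) | CC(O)[C@H]1C[C@@]1(C)CCC(=O)C(C)C | intermediate
9 | ethynylmagnesium bromide | C#C[Mg]Br | starting material
10 | benzyl(chloro)dimethylsilane | C[Si](C)(Cl)Cc1ccccc1 | starting material
11 | benzyl(ethynyl)dimethylsilane | C#C[Si](C)(C)Cc1ccccc1 | intermediate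
12 | (3R)-1-[benzyl(dimethyl)silyl]-5-[(1R,2S)-2-(1-hydroxyethyl)-1-methylcyclopropyl]-3-(propan-2-yl)pent-1-yn-3-ol (carbinol epimers in the hydroxyethyl group) | CC(O)[C@H]1C[C@@]1(C)CC[C@@](O)(C(C)C)C#C[Si](C)(C)Cc2ccccc2 | intermediate
13 | 1-[(1S,2R)-2-{(3R)-5-[benzyl(dimethyl)silyl]-3-hydroxy-3-(propan-2-yl)pent-4-yn-1-yl}-2-methylcyclopropyl]ethan-1-one | CC(=O)[C@H]1C[C@@]1(C)CC[C@@](O)(C(C)C)C#C[Si](C)(C)Cc2ccccc2 | intermediate
14 | methyltriphenylphosphonium bromide | C[P+](c1ccccc1)(c1ccccc1)c1ccccc1.[Br-] | starting material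
15 | (3R)-1-[benzyl(dimethyl)silyl]-5-[(1R,2R)-1-methyl-2-(prop-1-en-2-yl)cyclopropyl]-3-(propan-2-yl)pent-1-yn-3-ol | C=C(C)[C@H]1C[C@@]1(C)CC[C@@](O)(C(C)C)C#C[Si](C)(C)Cc2ccccc2 | intermediate
16 | (3R,8aR)-4-[benzyl(dimethyl)silyl]-6,8a-dimethyl-3-(propan-2-yl)-1,2,3,5,8,8a-hexahydroazulen-3-ol | CC1=CC[C@@]2(C)CC[C@@](O)(C(C)C)C2=C([Si](C)(C)Cc3ccccc3)C1 | intermediate
17 | cyclic siloxane: 2,2-dimethyl-2,5-dihydro-1,2-oxasilole fused across C3–C3a–C4 of 16 (O on C3, Si on C4) | CC1=CC[C@@]2(C)CC[C@]3(C(C)C)O[Si](C)(C)C(C1)=C23 | intermediate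
18 | (3R,3aR,8aR)-3-hydroxy-6,8a-dimethyl-3-(propan-2-yl)-2,3,3a,5,8,8a-hexahydroazulen-4(1H)-one | CC1=CC[C@@]2(C)CC[C@@](O)(C(C)C)[C@@H]2C(=O)C1 | intermediate
19 | (3R,3aR,8aS)-3-hydroxy-6,8a-dimethyl-3-(propan-2-yl)-2,3,3a,7,8,8a-hexahydroazulen-4(1H)-one | CC1=CC(=O)[C@@H]2[C@@](C)(CC1)CC[C@@]2(O)C(C)C | intermediate
20 | (3R,3aS,4S,8aS)-6,8a-dimethyl-3-(propan-2-yl)-1,2,3,3a,4,7,8,8a-octahydroazulene-3,4-diol | CC1=C[C@H](O)[C@@H]2[C@@](C)(CC1)CC[C@@]2(O)C(C)C | intermediate
21 | 4-(acetyloxy)benzoic acid | CC(=O)Oc1ccc(cc1)C(=O)O | starting material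
22 | (3R,3aS,4S,8aS)-3-hydroxy-6,8a-dimethyl-3-(propan-2-yl)-1,2,3,3a,4,7,8,8a-octahydroazulen-4-yl 4-(acetyloxy)benzoate | CC1=C[C@H](OC(=O)c2ccc(OC(C)=O)cc2)[C@@H]2[C@@](C)(CC1)CC[C@@]2(O)C(C)C | intermediate
23 | (3R,3aS,4S,8aS)-3-hydroxy-6,8a-dimethyl-3-(propan-2-yl)-1,2,3,3a,4,7,8,8a-octahydroazulen-4-yl 4-hydroxybenzoate | CC1=C[C@H](OC(=O)c2ccc(O)cc2)[C@@H]2[C@@](C)(CC1)CC[C@@]2(O)C(C)C | target

**Totals**
Total step count: 14. Longest linear sequence: 13 steps (steps 1–4 and 6–14, from nerol).

**Steps most likely to fail**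

1. Step 9 (the proposed new method). What may go wrong: rhodium may insert into the less substituted C7–C8 bond instead of the bond at the fully substituted carbon; the allyl unit may close at its inner carbon to give a (3+2) bicyclo[3.3.0]octene; or the cis-alkyl vinylcyclopropane may undergo the thermal homodienyl 1,5-hydrogen shift before it cyclises.
Fallback (known chemistry only): the cyclopropane line is given up and the bicycle is built by conjugate addition with enolate trapping, ring-closing metathesis and carbonyl addition. It sets out from methylmagnesium bromide 7, the only numbered compound it uses, and comes back to the route at enone 19. Commercial 3-ethoxycyclopent-2-en-1-one and (3-methylbut-3-en-1-yl)magnesium bromide should give, after acidic work-up (Stork–Danheiser transposition), 3-(3-methylbut-3-en-1-yl)cyclopent-2-en-1-one F1. Copper-catalysed asymmetric conjugate addition of 7 to F1 (CuBr·SMe2 5 mol %, chiral imidazolinium-derived carbene ligand chosen for the 3S product, Et2O, −30 °C) creates the quaternary carbon. The magnesium enolate is then trapped with acrolein anti to the longer chain to give (2S,3S)-2-(1-hydroxyprop-2-en-1-yl)-3-methyl-3-(3-methylbut-3-en-1-yl)cyclopentan-1-one F2. Ring-closing metathesis (second-generation Grubbs catalyst, (H2IMes)(PCy3)Cl2Ru=CHPh, CH2Cl2, 40 °C) closes the seven-membered ring with its trisubstituted alkene to give the bicyclic hydroxy ketone F3. Addition of i-PrMgCl/CeCl3 (THF, −78 °C) should occur from the face opposite the angular methyl group and give diol 20 together with its C4-epimeric diol F4. MnO2 then oxidises both allylic alcohols to 19, and steps 12–14 follow.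

2. Step 6. What may go wrong: poor facial selectivity, because the zinc catalyst has to tell an isopropyl group from a CH2CH2R chain, so both C3 epimers form.
Fallback: C3 is set by Sharpless asymmetric epoxidation and epoxy-chloride fragmentation instead of by a ketone addition. It sets out from 8 and comes back at 12. TESCl/imidazole protects the secondary alcohol as the triethylsilyl ether F5. Horner–Wadsworth–Emmons reaction with triethyl phosphonoacetate (NaH, THF, reflux) gives the (E)-enoate F6 (ester trans to isopropyl; the minor Z isomer is removed, or processed with the other tartrate). DIBAL-H gives the (E)-allylic alcohol F7, and Ti(OiPr)4, D-(−)-diethyl tartrate, t-BuOOH (4 Å MS, CH2Cl2, −20 °C) should give the (2R,3R)-epoxy alcohol F8. PPh3/CCl4 converts this into the epoxy chloride F9. n-BuLi (3.3 equiv, THF, −40 °C) effects the double elimination to the lithium acetylide of the (R)-propargylic alkoxide, which is C-silylated in the same flask with 10 to give the silyl ether F10. AcOH/THF/H2O removes the triethylsilyl group and returns 12.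

3. Step 11. What may go wrong: incomplete epimerisation at C3a under the amine base, or retro-aldol opening of the free β-hydroxy ketone before the ring fusion has equilibrated.
Fallback: the equilibration is done on the O-protected ketone with an alkoxide base. It sets out from 18 and comes back at 19. DBU as in step 11 moves the alkene and leaves 19 mixed with the cis-fused enone F11. TESOTf/2,6-lutidine (CH2Cl2, −78 → 0 °C) caps the tertiary hydroxyl of both, giving the cis-fused silyl ether F12 and the trans-fused silyl ether F13. NaOMe in MeOH equilibrates F12 into F13 through the cross-conjugated dienolate (no retro-aldol path is left), and HF·pyridine in THF returns 19.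

**Further compounds**
F1 | step 9 | 3-(3-methylbut-3-en-1-yl)cyclopent-2-en-1-one | CC(=C)CCC1=CC(=O)CC1
F2 | step 9 | (2S,3S)-2-(1-hydroxyprop-2-en-1-yl)-3-methyl-3-(3-methylbut-3-en-1-yl)cyclopentan-1-one (carbinol epimers) | C=CC(O)[C@H]1C(=O)CC[C@]1(C)CCC(C)=C
F3 | step 9 | (3aS,8aS)-4-hydroxy-6,8a-dimethyl-1,3a,4,7,8,8a-hexahydroazulen-3(2H)-one (C4 epimers) | CC1=CC(O)[C@@H]2[C@@](C)(CC1)CCC2=O
F4 | step 9 | (3R,3aS,4R,8aS)-6,8a-dimethyl-3-(propan-2-yl)-1,2,3,3a,4,7,8,8a-octahydroazulene-3,4-diol (C4 epimer of 20) | CC1=C[C@@H](O)[C@@H]2[C@@](C)(CC1)CC[C@@]2(O)C(C)C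
F5 | step 6 | 4-methyl-1-[(1R,2S)-1-methyl-2-{1-[(triethylsilyl)oxy]ethyl}cyclopropyl]pentan-3-one | CC(O[Si](CC)(CC)CC)[C@H]1C[C@@]1(C)CCC(=O)C(C)C
F6 | step 6 | ethyl (2E)-4-methyl-3-[2-((1R,2S)-1-methyl-2-{1-[(triethylsilyl)oxy]ethyl}cyclopropyl)ethyl]pent-2-enoate | CC(O[Si](CC)(CC)CC)[C@H]1C[C@@]1(C)CC/C(C(C)C)=C\C(=O)OCC
F7 | step 6 | (2E)-4-methyl-3-[2-((1R,2S)-1-methyl-2-{1-[(triethylsilyl)oxy]ethyl}cyclopropyl)ethyl]pent-2-en-1-ol | CC(O[Si](CC)(CC)CC)[C@H]1C[C@@]1(C)CC/C(C(C)C)=C\CO
F8 | step 6 | (2R,3R)-2,3-epoxy alcohol of F7: [(2R,3R)-3-[2-((1R,2S)-1-methyl-2-{1-[(triethylsilyl)oxy]ethyl}cyclopropyl)ethyl]-3-(propan-2-yl)oxiran-2-yl]methanol | CC(O[Si](CC)(CC)CC)[C@H]1C[C@@]1(C)CC[C@]2(C(C)C)O[C@@H]2CO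
F9 | step 6 | epoxy chloride of F8 (CH2OH replaced by CH2Cl, same epoxide configuration) | CC(O[Si](CC)(CC)CC)[C@H]1C[C@@]1(C)CC[C@]2(C(C)C)O[C@@H]2CCl
F10 | step 6 | triethylsilyl ether of 12 at the secondary hydroxyl | CC(O[Si](CC)(CC)CC)[C@H]1C[C@@]1(C)CC[C@@](O)(C(C)C)C#C[Si](C)(C)Cc2ccccc2
F11 | step 11 | (3R,3aS,8aS)-3-hydroxy-6,8a-dimethyl-3-(propan-2-yl)-2,3,3a,7,8,8a-hexahydroazulen-4(1H)-one (cis-fused C3a epimer of 19) | CC1=CC(=O)[C@H]2[C@@](C)(CC1)CC[C@@]2(O)C(C)C
F12 | step 11 | 3-O-triethylsilyl ether of F11 | CC1=CC(=O)[C@H]2[C@@](C)(CC1)CC[C@@]2(O[Si](CC)(CC)CC)C(C)C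
F13 | step 11 | 3-O-triethylsilyl ether of 19 | CC1=CC(=O)[C@@H]2[C@@](C)(CC1)CC[C@@]2(O[Si](CC)(CC)CC)C(C)C
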